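## Analysis of the target

The target is a flavone (2-aryl-4H-chromen-4-one). Ring A carries 5-OH, 6-OCH3 and 7-OH with C8 unsubstituted, ring C carries 3-OCH3, and ring B carries 4'-OH flanked by a 3-methylbut-2-enyl (prenyl) group at C3' and a 4-hydroxy-3-methylbutyl chain (C1''–C4'') at C5'. The only stereocentre is C3'' of that chain, (S)-configured. It lies three bonds from ring B and has no second stereo-element to relate to, so it must be set by a chiral reagent or catalyst. The sensitive groups are the prenyl alkene next to the free 4'-OH (acid closes it to a dimethylchroman, and hydrogenation or hydrogenolysis is excluded), the electron-rich ring A, the base-labile pyranone, and any α-methyl aldehyde on the way (epimerisation). Three things make the synthesis hard. A ring A ketone with two free ortho-hydroxyls can close ring C towards either the 6-methoxy or the 8-methoxy flavone. Ring B bears two C5 chains that differ only at their far ends. The stereocentre is remote. The strategy rests on one observation: the C5' chain is a prenyl group whose (E)-methyl carbon C4'' has been oxidised and whose C2''=C3'' bond has been reduced. A ring B with prenyl groups at both C3' and C5' has a mirror plane through C1' and C4', so the two groups are interchangeable by rotation about C2–C1'. A symmetric ring B can therefore be carried through the assembly and differentiated at the end, and the stereocentre is created in the last C–H bond-forming event.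

## Retrosynthetic reasoning

**20 ⇒ 19.** The three phenolic O–H bonds are traced back to methoxymethyl (MOM) ethers, cleaved in the last step. The acetals stay on until the end for three reasons. The allylic oxidation and the organometallic steps need capped phenols. At the enal stage a free 4'-OH could add to the neighbouring enal chain (5-exo oxa-Michael) and phenolates are tight ligands of the flavoenzyme used. Removing acetals from the saturated alcohol 19 is the safest moment, because no enal and no epimerisable centre are left.

**19 ⇒ 18 ⇒ 17.** The C4''–H bond of the alcohol and then the C2''–H and C3''–H bonds are cut, leading back to the (E)-2-methyl enal 17. This places the only stereocentre in the final skeletal operation, so no later step can erode it. The forward reaction must reduce one of three C=C bonds, with face control at the α-carbon, and must trap the labile α-methyl aldehyde 18 at once. An ene-reductase coupled to an alcohol dehydrogenase is designed for exactly this.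

**17 ⇒ 16.** The C4''=O bond is removed, giving the 3',5'-diprenyl flavone 16. The two prenyl groups are equivalent, so a Riley oxidation cannot give regioisomers. It oxidises the (E)-methyl group, which fixes the alkene geometry that the enzyme needs. The gain is that everything before 16 is symmetric in ring B.

**16 ⇒ 15 ⇒ 14 ⇒ 8 + 13.** Ring C is opened at O1–C2 (cyclodehydration), then at C2–C3 (Baker–Venkataraman acyl transfer), then at the ester C–O bond. This gives the ω-methoxy ketone 8 and the benzoic acid 13. The ω-methoxy group brings the 3-OCH3 in from the start, so no 3-hydroxylation is needed in the presence of prenyl alkenes. The cut is convergent and divides the molecule into halves of similar size.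

**8 ⇒ 5 + 6 ⇒ 4 ⇒ 2 ⇒ 1.** The aryl–acyl bond is cut to the bromophenol 5 and the Weinreb amide 6. Bromide 5 comes from phenol 4, and 4 comes from the symmetric bis-MOM ether 2 of diol 1 by C–H borylation and oxidation. This order is chosen because the hydroxyl introduced last is the only free one, and it sits para to the methoxy group. After acylation ortho to it, only this oxygen can become O1, so the methoxy group must end up at C6. The acylation is done through an aryllithium because MOM ethers would not survive Friedel–Crafts or Hoesch conditions.

**13 ⇒ 12 ⇒ 10 + 11 ⇒ 9.** The acid is traced to its methyl ester 12. The two aryl–CH2 bonds are cut to the diiodide 10 and the prenylstannane 11, a twofold Stille coupling on a purchasable diiodophenol 9. Cross-coupling is preferred to C-alkylation of a phenoxide because it gives no O-alkyl or mono-alkyl mixtures.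

## Alternatives that were turned down

**Alternative 1:** The stereocentre is made on a ring B building block by disconnecting the C3''–CH3 bond and the terminal C–O bond. The terminal alkene A2, [4-bromo-2-(but-3-enyl)-6-prenylphenoxy]triisopropylsilane, would undergo zirconium-catalysed asymmetric methylalumination (Me3Al, catalytic (NMI)2ZrCl2, that is bis(1-neomenthylindenyl)zirconium dichloride). Oxidation of the C–Al bond with O2 would give the (S)-alcohol A1.
- For: this is an established reagent-controlled route to the 2-methylalkan-1-ol motif. It needs no protein that must accept a large substrate. The trisubstituted prenyl alkene and the aryl bromide are inert to carboalumination. The enantiomeric purity can be measured and upgraded on a small molecule.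
- Against: methylalumination of unbranched terminal alkenes is usually less selective than an enzyme and tends to need an upgrading step. The centre is set early and carried through the whole flavone assembly. Ring B must be unsymmetrical from the outset, so a butenyl and a prenyl chain have to be installed one after the other, and the bromide must still be converted into an acylating partner.
- Comparison: it is stronger on precedent for the stereo-defining bond formation. The chosen strategy offers a symmetric ring B made in three steps, a stereocentre set last, and access to either enantiomer by enzyme choice.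

**Alternative 2:** Ring A is formed last by disconnecting C4a–C5. The pyranone A4, derived from kojic acid A5, carries the ring B aryl group at C2, the methoxy group at C3 and a CH2–CO–CH(OCH3)–CO2CH3 chain at C8a. It would be treated with Mg(OMe)2 or excess LiN(SiMe3)2 so that C4a acylates on the ester carbon. Enolisation of the new ring then gives the protected flavone A3.
- For: the 5,7-dihydroxy-6-methoxy pattern arises unambiguously and without ring A protecting groups. On this point it is stronger than the chosen route, which spends steps 1–4 on a differentiated ring A ketone.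
- Against: base removes the C8 and C6 protons first and gives stabilised enolates. C4a is only the α-terminus of an extended enolate and must attack an ester in competition with these resting states. The closure is biomimetic in type but thinly supported on pyranones. It would be attempted at the very end, on material that already contains a stereocentre made separately in ring B. Arylating the pyranone and building the keto ester chain add many steps.
- Comparison: it has better regiochemical economy in ring A. The chosen strategy offers a ring closure of a well-understood kind (Baker–Venkataraman) and places its one uncertain step where failure costs a two-step detour.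

**Alternative 3:** The flavone is cut at C2–C1'. The 3-methoxychromone A7 would be zincated at C2 with TMPZnCl·LiCl and coupled with the aryl bromide A8 (Pd(OAc)2, biaryl phosphine, Negishi coupling) to give the fully protected target A6.
- For: it is the most convergent plan. It avoids the buffered-acid cyclodehydration with MOM and prenyl groups on board, which is a weak point of the chosen route (step 10), and is stronger on that point.
- Against: A7 still needs the same regiodefined ring A ketone plus a one-carbon annulation. C8–H, flanked by O1 and the 7-O-MOM group, is a second possible metalation site. A8 must be unsymmetrical and enantioenriched before the coupling, so a separate asymmetric step and a stepwise installation of two different chains are required.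
- Comparison: it gains convergence and a milder union. The chosen strategy keeps ring B symmetric until the end, sets the stereocentre after all harsh steps, and is shorter overall.

Key step: step 12

Remark: compounds 1, 6, 9 and 11 are taken to be purchasable.

Remark: the phenols are carried as MOM ethers through the enzymatic reduction and released afterwards, for the reasons given under 20 ⇒ 19.

## Route

Step 1
Reactants: 1 2-methoxybenzene-1,3-diol
Product: 2 2-methoxy-1,3-bis(methoxymethoxy)benzene
Conditions: MOMCl (2.5 equiv), i-Pr2NEt, CH2Cl2, 0 °C → rt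
Reagents that add atoms: chloromethyl methyl ether, COCCl
Why: Base-mediated O-alkylation of both phenols (acetal protection). MOM ethers tolerate the iridium catalyst, organolithiums, amide bases and enzymes used later, and they can be removed at the end without hydrogenolysis or a strong Lewis acid, either of which would endanger the prenyl group.

Step 2
Reactants: 2 2-methoxy-1,3-bis(methoxymethoxy)benzene
Product: 4 4-methoxy-3,5-bis(methoxymethoxy)phenol, via pinacol arylboronate 3 (not isolated)
Conditions: [Ir(OMe)(cod)]2 (1.5 mol%), 4,4'-di-tert-butyl-2,2'-bipyridine (3 mol%), B2pin2 (1.0 equiv), THF, 70 °C; then aq. NaOH, H2O2, 0 °C → rt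
Reagents that add atoms: hydrogen peroxide, OO (phenolic oxygen); bis(pinacolato)diboron, CC1(C)OB(OC1(C)C)B1OC(C)(C)C(C)(C)O1 (boron of intermediate 3 only)
Why: Iridium-catalysed aromatic C–H borylation is governed by sterics, and C5 of 2 is the only C–H without an ortho substituent; alkaline peroxide then oxidises the C–B bond in place (one-pot borylation–oxidation). The new hydroxyl, para to the methoxy group, is the only free one, and this later fixes the 6-methoxy regiochemistry.

Step 3
Reactants: 4 4-methoxy-3,5-bis(methoxymethoxy)phenol
Product: 5 2-bromo-4-methoxy-3,5-bis(methoxymethoxy)phenol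
Conditions: NBS (1.0 equiv), CH2Cl2, −78 → −20 °C
Reagents that add atoms: N-bromosuccinimide, O=C1CCC(=O)N1Br
Why: Electrophilic aromatic bromination of a strongly activated phenol. C2 and C6 are equivalent and are the only free positions, so one equivalent at low temperature should stop at the monobromide.

Step 4
Reactants: 5 2-bromo-4-methoxy-3,5-bis(methoxymethoxy)phenol; 6 N,2-dimethoxy-N-methylacetamide
Product: 8 1-[6-hydroxy-3-methoxy-2,4-bis(methoxymethoxy)phenyl]-2-methoxyethan-1-one, via dilithio aryl phenoxide 7 (not isolated)
Conditions: n-BuLi (2.2 equiv), THF, −78 °C; then 6, −78 → 0 °C; aq. NH4Cl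
Reagents that add atoms: n-butyllithium, [Li]CCCC (lithium of intermediate 7 only)
Why: The first equivalent of n-BuLi deprotonates the phenol and the second effects bromine–lithium exchange, giving an aryllithium chelated by the neighbouring MOM oxygen. Weinreb amide acylation stops at the ketone because the tetrahedral adduct survives until work-up. The methoxyacetyl group is thus installed under basic conditions that MOM ethers tolerate.

Step 5
Reactants: 9 methyl 4-hydroxy-3,5-diiodobenzoate
Product: 10 methyl 3,5-diiodo-4-(methoxymethoxy)benzoate
Conditions: NaH, DMF, 0 °C; MOMCl, 0 °C → rt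
Reagents that add atoms: chloromethyl methyl ether, COCCl
Why: O-Alkylation of the acidic, hindered 2,6-diiodophenoxide. The phenol has to be masked for the coupling, the esterification and the allylic oxidation.

Step 6
Reactants: 10 methyl 3,5-diiodo-4-(methoxymethoxy)benzoate; 11 tributyl(3-methylbut-2-en-1-yl)stannane (2.5 equiv)
Product: 12 methyl 4-(methoxymethoxy)-3,5-bis(3-methylbut-2-en-1-yl)benzoate
Conditions: Pd(PPh3)4 (5 mol%), DMF, 95 °C
Reagents that add atoms: none
Why: Twofold Stille coupling: zerovalent palladium inserts into each C–I bond, the allylic stannane transmetalates, and reductive elimination at the unsubstituted allyl terminus gives the linear prenyl groups. The ester and the MOM ether are inert, and both positions receive the same group, so ring B stays symmetric.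

Step 7
Reactants: 12 methyl 4-(methoxymethoxy)-3,5-bis(3-methylbut-2-en-1-yl)benzoate
Product: 13 4-(methoxymethoxy)-3,5-bis(3-methylbut-2-en-1-yl)benzoic acid
Conditions: LiOH·H2O, THF–MeOH–H2O, 40 °C; then 1 M HCl to pH 4, 0 °C
Reagents that add atoms: lithium hydroxide, [Li+].[OH-]
Why: Saponification of an unhindered methyl benzoate. Acidifying only to pH 4 in the cold keeps the MOM ether.

Step 8
Reactants: 8 1-[6-hydroxy-3-methoxy-2,4-bis(methoxymethoxy)phenyl]-2-methoxyethan-1-one; 13 4-(methoxymethoxy)-3,5-bis(3-methylbut-2-en-1-yl)benzoic acid
Product: 14 4-methoxy-2-(2-methoxyacetyl)-3,5-bis(methoxymethoxy)phenyl 4-(methoxymethoxy)-3,5-bis(3-methylbut-2-en-1-yl)benzoate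
Conditions: EDC·HCl, DMAP, CH2Cl2, rt
Reagents that add atoms: none
Why: Steglich-type carbodiimide esterification of the chelated phenol. It is chosen over an acid chloride so that no HCl meets the MOM ethers, and it sets up the intramolecular acyl transfer.

Step 9
Reactants: 14 4-methoxy-2-(2-methoxyacetyl)-3,5-bis(methoxymethoxy)phenyl 4-(methoxymethoxy)-3,5-bis(3-methylbut-2-en-1-yl)benzoate
Product: 15 1-[6-hydroxy-3-methoxy-2,4-bis(methoxymethoxy)phenyl]-2-methoxy-3-[4-(methoxymethoxy)-3,5-bis(3-methylbut-2-en-1-yl)phenyl]propane-1,3-dione
Conditions: LiN(SiMe3)2 (3 equiv), THF, −78 → −10 °C; aq. NH4Cl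
Reagents that add atoms: none
Why: Baker–Venkataraman rearrangement: the enolate formed at the methoxy-bearing methylene attacks the neighbouring aryl ester through a six-membered transition state and expels the phenoxide, forming the future C2–C3 bond. The non-nucleophilic amide base spares the acetals and alkenes.

Step 10
Reactants: 15 1-[6-hydroxy-3-methoxy-2,4-bis(methoxymethoxy)phenyl]-2-methoxy-3-[4-(methoxymethoxy)-3,5-bis(3-methylbut-2-en-1-yl)phenyl]propane-1,3-dione
Product: 16 3,6-dimethoxy-5,7-bis(methoxymethoxy)-2-[4-(methoxymethoxy)-3,5-bis(3-methylbut-2-en-1-yl)phenyl]-4H-chromen-4-one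
Conditions: NaOAc, AcOH, 90 °C
Reagents that add atoms: none
Why: Cyclodehydration: the free phenol adds to the ring B ketone (6-exo-trig) to give the cyclic hemiketal, which loses water to the aromatic pyranone and forms O1–C2. Acetate-buffered acetic acid replaces mineral acid so that the MOM ethers and prenyl groups persist. Only the hydroxyl introduced in step 2 is free, so the methoxy group can only end up at C6.

Step 11
Reactants: 16 3,6-dimethoxy-5,7-bis(methoxymethoxy)-2-[4-(methoxymethoxy)-3,5-bis(3-methylbut-2-en-1-yl)phenyl]-4H-chromen-4-one
Product: 17 (2E)-4-[5-[3,6-dimethoxy-5,7-bis(methoxymethoxy)-4-oxo-4H-chromen-2-yl]-2-(methoxymethoxy)-3-(3-methylbut-2-en-1-yl)phenyl]-2-methylbut-2-enal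
Conditions: SeO2 (1.1 equiv), pyridine (cat.), 1,4-dioxane, 80 °C, stopped at partial conversion, recovered 16 recycled
Reagents that add atoms: selenium dioxide, O=[Se]=O
Why: Riley allylic oxidation (ene reaction at the trisubstituted alkene, [2,3]-sigmatropic shift, then oxidation of the allylic alcohol) selects the (E)-methyl of a prenyl group and gives the (E)-2-methyl enal. The two prenyl groups are equivalent, so either one gives the same product, and early interruption limits double oxidation.

Step 12
Reactants: 17 (2E)-4-[5-[3,6-dimethoxy-5,7-bis(methoxymethoxy)-4-oxo-4H-chromen-2-yl]-2-(methoxymethoxy)-3-(3-methylbut-2-en-1-yl)phenyl]-2-methylbut-2-enal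
Product: 19 2-{3-[(3S)-4-hydroxy-3-methylbutyl]-4-(methoxymethoxy)-5-(3-methylbut-2-en-1-yl)phenyl}-3,6-dimethoxy-5,7-bis(methoxymethoxy)-4H-chromen-4-one, via (S)-aldehyde 18 (not isolated)
Conditions: OYE2 (ene-reductase of Saccharomyces cerevisiae), NADP+ (cat.), NAD+ (cat.), D-glucose, glucose dehydrogenase, horse-liver alcohol dehydrogenase, KH2PO4/K2HPO4 buffer pH 7.0, 10% v/v DMSO, 30 °C
Reagents that add atoms: none
Why: Ene-reductases of the Old Yellow Enzyme family reduce carbonyl-activated alkenes: the aldehyde oxygen of 17 is held by two hydrogen-bond donors, reduced flavin mononucleotide delivers hydride from N5 to the β-carbon (the CH next to the benzylic CH2), and an active-site tyrosine protonates the α-carbon on the opposite face, a net anti addition of H2, with the flavin re-reduced by NADPH that glucose dehydrogenase regenerates from glucose. The closest known reactions are the reductions of α-methylcinnamaldehyde and 2-methylpent-2-enal to (S)-2-methyl aldehydes by the yeast enzymes, and the concurrent ene-reductase/alcohol dehydrogenase cascades that give (S)-2-methyl-3-arylpropan-1-ols. No ring is formed. The new stereocentre is the α-carbon, and its configuration is set by the face on which the enzyme protonates; for an (E)-enal bound in the usual orientation this should correspond to (S) here (CHO > CH2CH2Ar > CH3 > H), and it relies on the single (E) geometry supplied by step 11. The step needs chemoselectivity among three C=C bonds: only the enal alkene is polarised by a hydrogen-bonded carbonyl, the prenyl alkene is unactivated, and the tetrasubstituted, oxygen-bearing C2=C3 bond of the pyranone is not a substrate for this enzyme class. The phenols stay as MOM ethers because phenolates bind tightly over the flavin of these enzymes and because a free 4'-phenol could add to the enal by 5-exo oxa-Michael reaction, and the DMSO co-solvent keeps the lipophilic substrate available. The alcohol dehydrogenase reduces aldehyde 18 as it forms, so the α-methyl aldehyde has no time to enolise and the centre is locked in alcohol 19.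

Step 13
Reactants: 19 2-{3-[(3S)-4-hydroxy-3-methylbutyl]-4-(methoxymethoxy)-5-(3-methylbut-2-en-1-yl)phenyl}-3,6-dimethoxy-5,7-bis(methoxymethoxy)-4H-chromen-4-one
Product: 20 5,7-dihydroxy-2-{4-hydroxy-3-[(3S)-4-hydroxy-3-methylbutyl]-5-(3-methylbut-2-en-1-yl)phenyl}-3,6-dimethoxy-4H-chromen-4-one
Conditions: 3 M HCl, MeOH–THF, 40 °C, stopped on completion
Reagents that add atoms: none
Why: Acid-catalysed acetal exchange with methanol removes the three MOM ethers, the peri 5-O group fastest. Dilute acid at moderate temperature is the usual way to unmask prenylated phenols without closing the 4'-OH onto the adjacent alkene. The stereocentre is now a non-enolisable carbon and cannot epimerise.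

## Compound list

1 | 2-methoxybenzene-1,3-diol | COc1c(O)cccc1O | starting material
2 | 2-methoxy-1,3-bis(methoxymethoxy)benzene | COCOc1cccc(OCOC)c1OC | intermediate
3 | 2-[4-methoxy-3,5-bis(methoxymethoxy)phenyl]-4,4,5,5-tetramethyl-1,3,2-dioxaborolane | COCOc1cc(B2OC(C)(C)C(C)(C)O2)cc(OCOC)c1OC | intermediate
4 | 4-methoxy-3,5-bis(methoxymethoxy)phenol | COCOc1cc(O)cc(OCOC)c1OC | intermediate
5 | 2-bromo-4-methoxy-3,5-bis(methoxymethoxy)phenol | Oc1cc(OCOC)c(OC)c(OCOC)c1Br | intermediate
6 | N,2-dimethoxy-N-methylacetamide | COCC(=O)N(C)OC | starting material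
7 | lithium 2-lithio-4-methoxy-3,5-bis(methoxymethoxy)phenoxide | [Li]Oc1cc(OCOC)c(OC)c(OCOC)c1[Li] | intermediate
8 | 1-[6-hydroxy-3-methoxy-2,4-bis(methoxymethoxy)phenyl]-2-methoxyethan-1-one | COCC(=O)c1c(O)cc(OCOC)c(OC)c1OCOC | intermediate
9 | methyl 4-hydroxy-3,5-diiodobenzoate | COC(=O)c1cc(I)c(O)c(I)c1 | starting material
10 | methyl 3,5-diiodo-4-(methoxymethoxy)benzoate | COCOc1c(I)cc(C(=O)OC)cc1I | intermediate
11 | tributyl(3-methylbut-2-en-1-yl)stannane | CCCC[Sn](CCCC)(CCCC)CC=C(C)C | starting material
12 | methyl 4-(methoxymethoxy)-3,5-bis(3-methylbut-2-en-1-yl)benzoate | COCOc1c(CC=C(C)C)cc(C(=O)OC)cc1CC=C(C)C | intermediate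
13 | 4-(methoxymethoxy)-3,5-bis(3-methylbut-2-en-1-yl)benzoic acid | COCOc1c(CC=C(C)C)cc(C(=O)O)cc1CC=C(C)C | intermediate
14 | 4-methoxy-2-(2-methoxyacetyl)-3,5-bis(methoxymethoxy)phenyl 4-(methoxymethoxy)-3,5-bis(3-methylbut-2-en-1-yl)benzoate | COCC(=O)c1c(OC(=O)c2cc(CC=C(C)C)c(OCOC)c(CC=C(C)C)c2)cc(OCOC)c(OC)c1OCOC | intermediate
15 | 1-[6-hydroxy-3-methoxy-2,4-bis(methoxymethoxy)phenyl]-2-methoxy-3-[4-(methoxymethoxy)-3,5-bis(3-methylbut-2-en-1-yl)phenyl]propane-1,3-dione | COC(C(=O)c1c(O)cc(OCOC)c(OC)c1OCOC)C(=O)c1cc(CC=C(C)C)c(OCOC)c(CC=C(C)C)c1 | intermediate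
16 | 3,6-dimethoxy-5,7-bis(methoxymethoxy)-2-[4-(methoxymethoxy)-3,5-bis(3-methylbut-2-en-1-yl)phenyl]-4H-chromen-4-one | COCOc1cc2oc(-c3cc(CC=C(C)C)c(OCOC)c(CC=C(C)C)c3)c(OC)c(=O)c2c(OCOC)c1OC | intermediate
17 | (2E)-4-[5-[3,6-dimethoxy-5,7-bis(methoxymethoxy)-4-oxo-4H-chromen-2-yl]-2-(methoxymethoxy)-3-(3-methylbut-2-en-1-yl)phenyl]-2-methylbut-2-enal | COCOc1cc2oc(-c3cc(CC=C(C)C)c(OCOC)c(C/C=C(\C)C=O)c3)c(OC)c(=O)c2c(OCOC)c1OC | intermediate
18 | (2S)-4-[5-[3,6-dimethoxy-5,7-bis(methoxymethoxy)-4-oxo-4H-chromen-2-yl]-2-(methoxymethoxy)-3-(3-methylbut-2-en-1-yl)phenyl]-2-methylbutanal | COCOc1cc2oc(-c3cc(CC=C(C)C)c(OCOC)c(CC[C@H](C)C=O)c3)c(OC)c(=O)c2c(OCOC)c1OC | intermediate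
19 | 2-{3-[(3S)-4-hydroxy-3-methylbutyl]-4-(methoxymethoxy)-5-(3-methylbut-2-en-1-yl)phenyl}-3,6-dimethoxy-5,7-bis(methoxymethoxy)-4H-chromen-4-one | COCOc1cc2oc(-c3cc(CC=C(C)C)c(OCOC)c(CC[C@H](C)CO)c3)c(OC)c(=O)c2c(OCOC)c1OC | intermediate
20 | 5,7-dihydroxy-2-{4-hydroxy-3-[(3S)-4-hydroxy-3-methylbutyl]-5-(3-methylbut-2-en-1-yl)phenyl}-3,6-dimethoxy-4H-chromen-4-one | COc1c(O)cc2oc(-c3cc(CC=C(C)C)c(O)c(CC[C@H](C)CO)c3)c(OC)c(=O)c2c1O | target

## Step count and least certain steps

Total: 13 steps. Longest linear sequence: 10 steps (steps 1–4, then 8–13). The ring B arm (steps 5–7) joins at step 8.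

**Step 12 (key step).** The most likely failure is slow or absent turnover, because the large, water-insoluble flavone end of 17 may not allow the enal to sit productively over the flavin. Next in likelihood are insufficient or inverted face selectivity for this γ-aryl enal, and direct carbonyl reduction of the enal by the dehydrogenase to an allylic alcohol that the ene-reductase cannot reduce. The fallback is a chemical asymmetric hydrogenation at the acid oxidation level. It sets out from 17. Pinnick oxidation (NaClO2, NaH2PO4, 2-methylbut-2-ene, t-BuOH–H2O) should give the (E)-2-methylbut-2-enoic acid F1. Carboxylate-directed hydrogenation with Ru(OAc)2[(S)-BINAP] and H2 in MeOH, the standard reaction of tiglic-acid-type substrates, should give the (S)-2-methylbutanoic acid F2 and leave the uncoordinated prenyl and pyranone alkenes alone; the ligand enantiomer is chosen by analogy and would have to be confirmed. Activation with isobutyl chloroformate and N-methylmorpholine to the mixed carbonic anhydride F3, then NaBH4 in THF–H2O at 0 °C, returns to the route at 19.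

**Step 11.** The two prenyl groups do not influence each other, so oxidation is likely to run on at the second group, and allylic alcohol and enal may form side by side. Selenous acid may also begin to cleave MOM ethers. The fallback replaces C–H oxidation by alkene exchange. From 16, cross-metathesis with excess methacrolein and the second-generation Hoveyda–Grubbs catalyst (toluene, 80 °C) should exchange the isopropylidene end of one prenyl group for the (E)-2-methyl enal terminus and give 17 directly, with recovered 16 recycled. This passes through no new isolated compound (F0).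

**Step 10.** Acetolysis of MOM ethers in hot acetic acid, first at the peri 5-O position, or stalling at the cyclic hemiketal, would give mixtures. The fallback accepts the deprotection. From 15, methanolic HCl at 50 °C for a short time should close ring C and remove all three MOM groups, giving 5,7-dihydroxy-2-[4-hydroxy-3,5-bis(3-methylbut-2-en-1-yl)phenyl]-3,6-dimethoxy-4H-chromen-4-one F4. Exhaustive re-protection (NaH, excess MOMCl, DMF) returns to the route at 16.

**Step 4.** Proton transfer from the acidic α-methylene of amide 6 to the hindered aryllithium, or butylation of the aryllithium by the butyl bromide formed in the exchange, would return debrominated or alkylated material. The fallback builds the side chain by electrophilic formylation. From 4 (bypassing 5), ortho-formylation with MgCl2, Et3N and paraformaldehyde in MeCN at reflux should give 6-hydroxy-3-methoxy-2,4-bis(methoxymethoxy)benzaldehyde F5. Addition of methoxymethyllithium (from Bu3SnCH2OMe and n-BuLi, in excess to absorb the phenolic proton) gives 2-(1-hydroxy-2-methoxyethyl)-4-methoxy-3,5-bis(methoxymethoxy)phenol F6. MnO2 oxidation of the benzylic alcohol returns to the route at 8.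

**Step 13.** Once the 4'-O-MOM group is lost, acid can promote addition of the free 4'-hydroxyl to the neighbouring prenyl alkene (chroman closure) before the remaining acetals are gone. The fallback avoids Brønsted acid by going through silyl ethers. From 19, TMSOTf and 2,2'-bipyridyl in CH2Cl2 should convert the aryl MOM ethers into aryl trimethylsilyl ethers and silylate the primary alcohol, giving the tetrakis(trimethylsilyl) ether F7. Mild hydrolysis (K2CO3, MeOH–H2O) then gives 20.

## Further compounds

F1 | step 12 | (2E)-4-[5-[3,6-dimethoxy-5,7-bis(methoxymethoxy)-4-oxo-4H-chromen-2-yl]-2-(methoxymethoxy)-3-(3-methylbut-2-en-1-yl)phenyl]-2-methylbut-2-enoic acid | COCOc1cc2oc(-c3cc(CC=C(C)C)c(OCOC)c(C/C=C(\C)C(=O)O)c3)c(OC)c(=O)c2c(OCOC)c1OC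
F2 | step 12 | (2S)-4-[5-[3,6-dimethoxy-5,7-bis(methoxymethoxy)-4-oxo-4H-chromen-2-yl]-2-(methoxymethoxy)-3-(3-methylbut-2-en-1-yl)phenyl]-2-methylbutanoic acid | COCOc1cc2oc(-c3cc(CC=C(C)C)c(OCOC)c(CC[C@H](C)C(=O)O)c3)c(OC)c(=O)c2c(OCOC)c1OC
F3 | step 12 | mixed anhydride of F2 with isobutyl hydrogen carbonate | COCOc1cc2oc(-c3cc(CC=C(C)C)c(OCOC)c(CC[C@H](C)C(=O)OC(=O)OCC(C)C)c3)c(OC)c(=O)c2c(OCOC)c1OC
F0 | step 11 | none | none
F4 | step 10 | 5,7-dihydroxy-2-[4-hydroxy-3,5-bis(3-methylbut-2-en-1-yl)phenyl]-3,6-dimethoxy-4H-chromen-4-one | COc1c(O)cc2oc(-c3cc(CC=C(C)C)c(O)c(CC=C(C)C)c3)c(OC)c(=O)c2c1O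
F5 | step 4 | 6-hydroxy-3-methoxy-2,4-bis(methoxymethoxy)benzaldehyde | O=Cc1c(O)cc(OCOC)c(OC)c1OCOC
F6 | step 4 | 2-(1-hydroxy-2-methoxyethyl)-4-methoxy-3,5-bis(methoxymethoxy)phenol (racemic) | COCC(O)c1c(O)cc(OCOC)c(OC)c1OCOC
F7 | step 13 | 3,6-dimethoxy-2-{3-[(3S)-3-methyl-4-(trimethylsilyloxy)butyl]-5-(3-methylbut-2-en-1-yl)-4-(trimethylsilyloxy)phenyl}-5,7-bis(trimethylsilyloxy)-4H-chromen-4-one | COc1c(O[Si](C)(C)C)cc2oc(-c3cc(CC=C(C)C)c(O[Si](C)(C)C)c(CC[C@H](C)CO[Si](C)(C)C)c3)c(OC)c(=O)c2c1O[Si](C)(C)C
A1 | alternative 1 | (2S)-4-[5-bromo-3-(3-methylbut-2-en-1-yl)-2-(triisopropylsilyloxy)phenyl]-2-methylbutan-1-ol | CC(C)=CCc1cc(Br)cc(CC[C@H](C)CO)c1O[Si](C(C)C)(C(C)C)C(C)C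
A2 | alternative 1 | [4-bromo-2-(but-3-en-1-yl)-6-(3-methylbut-2-en-1-yl)phenoxy]triisopropylsilane | C=CCCc1cc(Br)cc(CC=C(C)C)c1O[Si](C(C)C)(C(C)C)C(C)C
A3 | alternative 2 | 2-{3-[(3S)-4-(tert-butyldimethylsilyloxy)-3-methylbutyl]-4-(methoxymethoxy)-5-(3-methylbut-2-en-1-yl)phenyl}-5,7-dihydroxy-3,6-dimethoxy-4H-chromen-4-one | COc1c(O)cc2oc(-c3cc(CC=C(C)C)c(OCOC)c(CC[C@H](C)CO[Si](C)(C)C(C)(C)C)c3)c(OC)c(=O)c2c1O
A4 | alternative 2 | methyl 4-[6-{3-[(3S)-4-(tert-butyldimethylsilyloxy)-3-methylbutyl]-4-(methoxymethoxy)-5-(3-methylbut-2-en-1-yl)phenyl}-5-methoxy-4-oxo-4H-pyran-2-yl]-2-methoxy-3-oxobutanoate | COC(=O)C(OC)C(=O)Cc1cc(=O)c(OC)c(-c2cc(CC=C(C)C)c(OCOC)c(CC[C@H](C)CO[Si](C)(C)C(C)(C)C)c2)o1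
A5 | alternative 2 | kojic acid, 5-hydroxy-2-(hydroxymethyl)-4H-pyran-4-one | OCc1cc(=O)c(O)co1
A6 | alternative 3 | 2-{3-[(3S)-4-(tert-butyldimethylsilyloxy)-3-methylbutyl]-4-(methoxymethoxy)-5-(3-methylbut-2-en-1-yl)phenyl}-3,6-dimethoxy-5,7-bis(methoxymethoxy)-4H-chromen-4-one | COCOc1cc2oc(-c3cc(CC=C(C)C)c(OCOC)c(CC[C@H](C)CO[Si](C)(C)C(C)(C)C)c3)c(OC)c(=O)c2c(OCOC)c1OC
A7 | alternative 3 | 3,6-dimethoxy-5,7-bis(methoxymethoxy)-4H-chromen-4-one | COCOc1cc2occ(OC)c(=O)c2c(OCOC)c1OC
A8 | alternative 3 | {(2S)-4-[5-bromo-2-(methoxymethoxy)-3-(3-methylbut-2-en-1-yl)phenyl]-2-methylbutoxy}(tert-butyl)dimethylsilane | COCOc1c(CC=C(C)C)cc(Br)cc1CC[C@H](C)CO[Si](C)(C)C(C)(C)C
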